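**Plan**

- Cuts: the four outer phenols are traced back to benzyl ethers. Ring A is opened at the bond between its acyl-bearing C1 and the oxygenated C6. The chain that results is cut at C4–C5 (acyl transfer), at the CH2 bond on C4 (ring B arm) and at the CH2 bond on C2 (ring C arm).
- Enabling feature: ring A has oxygen on C2, C4 and C6, a ketone on C1 and carbon substituents on C3 and C5. It is therefore the aromatic tautomer of a 2-acylcyclohexane-1,3,5-trione, and ring A C1 to C6 correspond to chain C6, C5, C4, C3, C2 and C1 of a 2,4-disubstituted 3,5,7-triketo ester.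
- Arms: rings B and C both come from 2-methylphloroglucinol by acylation, double O-benzylation, O-methylation, formylation, reduction and bromination.
- Chain: the ring C bromide alkylates methyl acetoacetate at C2. The dianion is then acylated at C4 by a Weinreb amide of (R)-4-methyl-3-oxohexanoic acid with C7 masked as a ketal. The ring B bromide enters last at the new diketone methylene under carbonate, so the acetyl group never meets a strong base.
- End game: ketal hydrolysis frees the triketo ester, Mg(OMe)2 folds it into ring A (the only ring made), and hydrogenolysis finishes the route.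
- Stereochemistry: the single (R) centre is bought with (R)-2-methylbutanoic acid. The ketal keeps its C–H non-acidic through the basic steps, and the C2 and C4 epimers disappear on aromatisation.

Key step: step 20

Assumption: 18 is bought enantiopure. Compounds 25–28 are drawn as keto forms and handled as mixtures of tautomers and of epimers at C2 and C4, which does not matter because both carbons become sp2 in step 20.

Notation: chain atoms C1–C10 are those of decanoate 28 (C1 = ester carbon). Arm B = [3-acetyl-2,6-bis(benzyloxy)-4-methoxy-5-methylphenyl]methyl. Arm C = [2,6-bis(benzyloxy)-4-methoxy-3-methyl-5-(2-methylpropanoyl)phenyl]methyl.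

**Route**

Step 1
Reactants: 1 2-methylbenzene-1,3,5-triol; 2 2-methylpropanoyl chloride (isobutyryl chloride)
Product: 3 2-methyl-1-(2,4,6-trihydroxy-3-methylphenyl)propan-1-one
Conditions: AlCl3 (3.5 equiv), CH2Cl2–PhNO2, 0 → 40 °C; then ice/1 M HCl
Reagents that add atoms: none
Why: Friedel–Crafts acylation of an electron-rich phloroglucinol, in which the two free ring positions of 1 are equivalent and the first acyl group, hydrogen-bonded to its ortho hydroxyls, deactivates the ring towards a second acylation.

Step 2
Reactants: 3 2-methyl-1-(2,4,6-trihydroxy-3-methylphenyl)propan-1-one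
Product: 4 1-[4,6-bis(benzyloxy)-2-hydroxy-3-methylphenyl]-2-methylpropan-1-one
Conditions: BnBr (2.1 equiv), K2CO3 (2.2 equiv), DMF, rt
Reagents that add atoms: benzyl bromide, BrCc1ccccc1
Why: Williamson etherification under carbonate, selective because the para hydroxyl is not hydrogen-bonded and reacts first, and of the two chelated ortho hydroxyls the one beside the ring C–H is far more accessible than the one wedged between ketone and methyl group, a pattern well known from partial alkylation of C-methylated phloroacylphenones.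

Step 3
Reactants: 4 1-[4,6-bis(benzyloxy)-2-hydroxy-3-methylphenyl]-2-methylpropan-1-one
Product: 5 1-[4,6-bis(benzyloxy)-2-methoxy-3-methylphenyl]-2-methylpropan-1-one
Conditions: MeI (3 equiv), K2CO3 (2 equiv), DMF, 50 °C
Reagents that add atoms: iodomethane, CI
Why: Williamson methylation of the last, chelated and hindered phenol, which needs only a small electrophile, a polar aprotic solvent and gentle heating, while carbonate is too weak to enolise the aryl ketone.

Step 4
Reactants: 5 1-[4,6-bis(benzyloxy)-2-methoxy-3-methylphenyl]-2-methylpropan-1-one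
Product: 7 2,6-bis(benzyloxy)-4-methoxy-3-methyl-5-(2-methylpropanoyl)benzaldehyde, via ring C iminium chloride 6 (not isolated)
Conditions: POCl3 (1.5 equiv), DMF, 0 °C → rt; then H2O
Reagents that add atoms: N,N-dimethylformamide, CN(C)C=O; water, O
Why: Vilsmeier–Haack formylation at the only free ring position, which lies ortho to both benzyloxy groups and para to the methoxy group, while the ketone is twisted out of conjugation by its two ortho substituents and deactivates little, and benzyl ethers tolerate the reagent.

Step 5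
Reactants: 7 2,6-bis(benzyloxy)-4-methoxy-3-methyl-5-(2-methylpropanoyl)benzaldehyde
Product: 8 1-[2,4-bis(benzyloxy)-3-(hydroxymethyl)-6-methoxy-5-methylphenyl]-2-methylpropan-1-one
Conditions: NaBH4 (0.5 equiv), THF–MeOH, −20 °C
Reagents that add atoms: none
Why: Chemoselective borohydride reduction, since an aldehyde is reduced much faster at low temperature than an aryl ketone flanked by two ortho alkoxy groups.

Step 6
Reactants: 8 1-[2,4-bis(benzyloxy)-3-(hydroxymethyl)-6-methoxy-5-methylphenyl]-2-methylpropan-1-one
Product: 9 1-[2,4-bis(benzyloxy)-3-(bromomethyl)-6-methoxy-5-methylphenyl]-2-methylpropan-1-one (ring C bromide)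
Conditions: PBr3 (0.4 equiv), CH2Cl2, 0 °C; aq NaHCO3 wash, used crude at once
Reagents that add atoms: phosphorus tribromide, BrP(Br)Br
Why: Conversion of a benzylic alcohol into the bromide with PBr3 (SN2 on the phosphite ester), clean here because the hexasubstituted ring offers no position for Friedel–Crafts self-condensation.

Step 7
Reactants: 1 2-methylbenzene-1,3,5-triol; 10 acetyl chloride
Product: 11 1-(2,4,6-trihydroxy-3-methylphenyl)ethan-1-one
Conditions: AlCl3 (3.5 equiv), CH2Cl2–PhNO2, 0 → 40 °C; then ice/1 M HCl
Reagents that add atoms: none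
Why: Friedel–Crafts acylation, governed by the same equivalence of the two free positions and the same deactivation after the first acylation as in step 1.

Step 8
Reactants: 11 1-(2,4,6-trihydroxy-3-methylphenyl)ethan-1-one
Product: 12 1-[4,6-bis(benzyloxy)-2-hydroxy-3-methylphenyl]ethan-1-one
Conditions: BnBr (2.1 equiv), K2CO3 (2.2 equiv), DMF, rt
Reagents that add atoms: benzyl bromide, BrCc1ccccc1
Why: Williamson etherification with the selectivity of step 2, leaving untouched the hydroxyl that is both chelated to the acetyl group and shielded by the neighbouring methyl group.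

Step 9
Reactants: 12 1-[4,6-bis(benzyloxy)-2-hydroxy-3-methylphenyl]ethan-1-one
Product: 13 1-[4,6-bis(benzyloxy)-2-methoxy-3-methylphenyl]ethan-1-one
Conditions: MeI (3 equiv), K2CO3 (2 equiv), DMF, 50 °C
Reagents that add atoms: iodomethane, CI
Why: Williamson methylation of the remaining chelated phenol, with a base too weak to C-methylate the acetyl group.

Step 10
Reactants: 13 1-[4,6-bis(benzyloxy)-2-methoxy-3-methylphenyl]ethan-1-one
Product: 15 3-acetyl-2,6-bis(benzyloxy)-4-methoxy-5-methylbenzaldehyde, via ring B iminium chloride 14 (not isolated)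
Conditions: POCl3 (1.3 equiv), DMF, 0 °C → rt; then H2O
Reagents that add atoms: N,N-dimethylformamide, CN(C)C=O; water, O
Why: Vilsmeier–Haack formylation of the last free position, placed after O-methylation because a free ortho-hydroxyacetophenone would be diverted to a 3-formylchromone, and kept at or below room temperature so that the slower chloroformylation of the methyl ketone does not compete.

Step 11
Reactants: 15 3-acetyl-2,6-bis(benzyloxy)-4-methoxy-5-methylbenzaldehyde
Product: 16 1-[2,4-bis(benzyloxy)-3-(hydroxymethyl)-6-methoxy-5-methylphenyl]ethan-1-one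
Conditions: NaBH4 (0.5 equiv), THF–MeOH, −20 °C
Reagents that add atoms: none
Why: Chemoselective borohydride reduction of the aldehyde in the presence of a doubly ortho-substituted and therefore sluggish acetophenone carbonyl.

Step 12
Reactants: 16 1-[2,4-bis(benzyloxy)-3-(hydroxymethyl)-6-methoxy-5-methylphenyl]ethan-1-one
Product: 17 1-[2,4-bis(benzyloxy)-3-(bromomethyl)-6-methoxy-5-methylphenyl]ethan-1-one (ring B bromide)
Conditions: PBr3 (0.4 equiv), CH2Cl2, 0 °C; aq NaHCO3 wash, used crude at once
Reagents that add atoms: phosphorus tribromide, BrP(Br)Br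
Why: Bromination of a benzylic alcohol with PBr3 as in step 6, the ketone being inert to the reagent at this temperature.

Step 13
Reactants: 18 (2R)-2-methylbutanoic acid; 19 potassium methyl malonate
Product: 21 methyl (4R)-4-methyl-3-oxohexanoate, via acyl imidazolide 20 (not isolated)
Conditions: CDI, THF, rt; then 19, MgCl2, Et3N, MeCN, rt; 1 M HCl
Reagents that add atoms: 1,1'-carbonyldiimidazole, O=C(n1ccnc1)n1ccnc1 (supplies the imidazolyl group of 20; none of its atoms remain in 21)
Why: Masamune–Brooks homologation, in which the acyl imidazolide C-acylates the magnesium enolate of the malonate half-ester and the adduct decarboxylates on acidification, under conditions mild enough to keep alpha-stereocentres of carboxylic acids intact.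

Step 14
Reactants: 21 methyl (4R)-4-methyl-3-oxohexanoate
Product: 22 methyl 2-{2-[(2R)-butan-2-yl]-1,3-dioxolan-2-yl}acetate
Conditions: TMSOCH2CH2OTMS, TMSOTf (cat.), CH2Cl2, −78 → −20 °C; pyridine quench
Reagents that add atoms: 1,2-bis(trimethylsilyloxy)ethane, C[Si](C)(C)OCCO[Si](C)(C)C
Why: Noyori ketalisation, driven by formation of the Si–O–Si bond and run cold so that no enol ether equilibrium can touch the neighbouring (R) centre, whose C–H is from here on no longer alpha to a carbonyl group.

Step 15
Reactants: 22 methyl 2-{2-[(2R)-butan-2-yl]-1,3-dioxolan-2-yl}acetate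
Product: 23 2-{2-[(2R)-butan-2-yl]-1,3-dioxolan-2-yl}-N-methoxy-N-methylacetamide
Conditions: MeNHOMe·HCl, iPrMgCl, THF, −20 → 0 °C
Reagents that add atoms: N,O-dimethylhydroxylamine hydrochloride, CNOC.Cl
Why: Weinreb amide formation by aminolysis of the ester with the chloromagnesium amide, a standard reaction of enolisable esters that leaves the ketal and the stereocentre untouched.

Step 16
Reactants: 24 methyl acetoacetate; 9 ring C bromide
Product: 25 methyl 2-(arm C)-3-oxobutanoate (racemic at C2)
Conditions: 24 (2 equiv), K2CO3, acetone, rt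
Reagents that add atoms: none
Why: Acetoacetic ester alkylation (SN2 of the stabilised enolate on a reactive benzylic bromide), with excess 24 suppressing double alkylation, the new C2 centre forming as a racemate that is erased in step 20.

Step 17
Reactants: 25 methyl 2-(arm C)-3-oxobutanoate; 23 Weinreb amide
Product: 26 methyl 2-(arm C)-6-{2-[(2R)-butan-2-yl]-1,3-dioxolan-2-yl}-3,5-dioxohexanoate
Conditions: LiN(iPr)2 (3.2 equiv), THF, −78 → −20 °C; then 23, −78 → 0 °C; aq NH4Cl
Reagents that add atoms: none
Why: Gamma-acylation of a beta-keto ester dianion with a Weinreb amide, in which the terminal carbanion is the most nucleophilic site, the chelated tetrahedral adduct survives until the quench so that the acidic product cannot consume dianion, and the third equivalent of base covers any enolisation of the isobutyryl group, whose tetrasubstituted and doubly ortho-shielded enolate is inert and simply reprotonates.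

Step 18
Reactants: 26 methyl 2-(arm C)-6-{2-[(2R)-butan-2-yl]-1,3-dioxolan-2-yl}-3,5-dioxohexanoate; 17 ring B bromide
Product: 27 methyl 4-(arm B)-2-(arm C)-6-{2-[(2R)-butan-2-yl]-1,3-dioxolan-2-yl}-3,5-dioxohexanoate
Conditions: K2CO3 (1.1 equiv), acetone, 0 °C → rt
Reagents that add atoms: none
Why: Carbonate-mediated C-alkylation of a 1,3-diketone, regioselective because C4 is the only doubly activated methylene (more acidic and less hindered than the tertiary C2–H, while C6 adjoins a ketal) and mild enough that the methyl ketone of ring B is never enolised, the new C4 centre forming without control and being erased in step 20.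

Step 19
Reactants: 27 methyl 4-(arm B)-2-(arm C)-6-{2-[(2R)-butan-2-yl]-1,3-dioxolan-2-yl}-3,5-dioxohexanoate
Product: 28 methyl (8R)-4-(arm B)-2-(arm C)-8-methyl-3,5,7-trioxodecanoate
Conditions: 1 M HCl, THF, rt; used without chromatography
Reagents that add atoms: water, O
Why: Acid-catalysed hydrolysis of a dioxolane, assisted by the beta-carbonyl group, under conditions too mild to cleave aryl benzyl ethers or to dehydrate the triketone, the liberated C7 ketone enolising towards C6 and not towards the (R) centre.

Step 20
Reactants: 28 methyl (8R)-4-(arm B)-2-(arm C)-8-methyl-3,5,7-trioxodecanoate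
Product: 30 (2R)-1-[3-(arm B)-5-(arm C)-2,4,6-trihydroxyphenyl]-2-methylbutan-1-one (tetra-O-benzyl target), via cyclic trione tautomer 29 (not isolated)
Conditions: Mg(OMe)2 (5 equiv), MeOH–THF, reflux; then cold 1 M HCl
Reagents that add atoms: none
Why: Mg(OMe)2 enolises first the only unsubstituted 1,3-diketone methylene (chain C6), this magnesium-bound enolate adds to the ester carbonyl C1, methoxide is expelled, and the 2-acylcyclohexane-1,3,5-trione 29 tautomerises to the arene and is trapped as its phenoxide, which makes the sequence irreversible. The closest known reaction type is the Claisen (Dieckmann) cyclisation of 3,5,7-triketo esters, or of the 4-hydroxy-2-pyrones derived from them, to acylphloroglucinols under magnesium or alkali alkoxide. Ring A closes in the 6-exo-trig mode through the new bond between ring A C1 (chain C6) and ring A C6 (chain C1). No stereocentre is formed, the epimers at C2 and C4 converge because both carbons become sp2, and C8 keeps its (R) configuration because the C7 carbonyl is tied up first in the chelated C5–C7 enolate and then in the vinylogous carboxylate of the product, so that C8–H is never the proton removed. The step needs C-acylation at C1 to win over aldol closure (C2 onto C7), lactonisation and retro-Claisen scission: the aldol adduct would hold a quaternary C2 beside a carbinol bearing sec-butyl, cannot aromatise and reverts, the pyrone formed by O-acylation is reopened by methoxide to the same enolate, and chelation keeps free methoxide low and the ketones enolised. The arms on C2 and C4 lower the acidity of these positions, which leaves the ester un-enolised and electrophilic, and the benzyl ethers stop rings B and C from departing as phenoxides, so the methylene bridges cannot exchange under base.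

Step 21
Reactants: 30 tetra-O-benzyl target
Product: 31 CNP0169975.1, (2R)-1-[3-[(3-acetyl-2,6-dihydroxy-4-methoxy-5-methylphenyl)methyl]-5-{[2,6-dihydroxy-4-methoxy-3-methyl-5-(2-methylpropanoyl)phenyl]methyl}-2,4,6-trihydroxyphenyl]-2-methylbutan-1-one
Conditions: H2 (1 atm), Pd/C, EtOAc–MeOH, rt
Reagents that add atoms: none
Why: Hydrogenolysis of aryl benzyl ethers over palladium under neutral conditions, which spares the chelated aryl ketones and the diarylmethane bridges and avoids acid- or base-induced exchange of methylene-bridged phloroglucinol units.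

**Compound list**

1 | 2-methylbenzene-1,3,5-triol | Cc1c(O)cc(O)cc1O | starting material
2 | 2-methylpropanoyl chloride | CC(C)C(=O)Cl | starting material
3 | 2-methyl-1-(2,4,6-trihydroxy-3-methylphenyl)propan-1-one | CC(C)C(=O)c1c(O)cc(O)c(C)c1O | intermediate
4 | 1-[4,6-bis(benzyloxy)-2-hydroxy-3-methylphenyl]-2-methylpropan-1-one | CC(C)C(=O)c1c(OCc2ccccc2)cc(OCc2ccccc2)c(C)c1O | intermediate
5 | 1-[4,6-bis(benzyloxy)-2-methoxy-3-methylphenyl]-2-methylpropan-1-one | CC(C)C(=O)c1c(OCc2ccccc2)cc(OCc2ccccc2)c(C)c1OC | intermediate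
6 | ring C iminium chloride, N-{[2,6-bis(benzyloxy)-4-methoxy-3-methyl-5-(2-methylpropanoyl)phenyl]methylidene}-N-methylmethanaminium chloride | C[N+](C)=Cc1c(OCc2ccccc2)c(C)c(OC)c(C(=O)C(C)C)c1OCc1ccccc1.[Cl-] | intermediate (not isolated)
7 | 2,6-bis(benzyloxy)-4-methoxy-3-methyl-5-(2-methylpropanoyl)benzaldehyde | O=Cc1c(OCc2ccccc2)c(C)c(OC)c(C(=O)C(C)C)c1OCc1ccccc1 | intermediate
8 | 1-[2,4-bis(benzyloxy)-3-(hydroxymethyl)-6-methoxy-5-methylphenyl]-2-methylpropan-1-one | OCc1c(OCc2ccccc2)c(C)c(OC)c(C(=O)C(C)C)c1OCc1ccccc1 | intermediate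
9 | 1-[2,4-bis(benzyloxy)-3-(bromomethyl)-6-methoxy-5-methylphenyl]-2-methylpropan-1-one | BrCc1c(OCc2ccccc2)c(C)c(OC)c(C(=O)C(C)C)c1OCc1ccccc1 | intermediate
10 | acetyl chloride | CC(=O)Cl | starting material
11 | 1-(2,4,6-trihydroxy-3-methylphenyl)ethan-1-one | CC(=O)c1c(O)cc(O)c(C)c1O | intermediate
12 | 1-[4,6-bis(benzyloxy)-2-hydroxy-3-methylphenyl]ethan-1-one | CC(=O)c1c(OCc2ccccc2)cc(OCc2ccccc2)c(C)c1O | intermediate
13 | 1-[4,6-bis(benzyloxy)-2-methoxy-3-methylphenyl]ethan-1-one | CC(=O)c1c(OCc2ccccc2)cc(OCc2ccccc2)c(C)c1OC | intermediate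
14 | ring B iminium chloride, N-{[3-acetyl-2,6-bis(benzyloxy)-4-methoxy-5-methylphenyl]methylidene}-N-methylmethanaminium chloride | C[N+](C)=Cc1c(OCc2ccccc2)c(C)c(OC)c(C(C)=O)c1OCc1ccccc1.[Cl-] | intermediate (not isolated)
15 | 3-acetyl-2,6-bis(benzyloxy)-4-methoxy-5-methylbenzaldehyde | O=Cc1c(OCc2ccccc2)c(C)c(OC)c(C(C)=O)c1OCc1ccccc1 | intermediate
16 | 1-[2,4-bis(benzyloxy)-3-(hydroxymethyl)-6-methoxy-5-methylphenyl]ethan-1-one | OCc1c(OCc2ccccc2)c(C)c(OC)c(C(C)=O)c1OCc1ccccc1 | intermediate
17 | 1-[2,4-bis(benzyloxy)-3-(bromomethyl)-6-methoxy-5-methylphenyl]ethan-1-one | BrCc1c(OCc2ccccc2)c(C)c(OC)c(C(C)=O)c1OCc1ccccc1 | intermediate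
18 | (2R)-2-methylbutanoic acid | CC[C@@H](C)C(=O)O | starting material
19 | potassium methyl malonate | COC(=O)CC(=O)[O-].[K+] | starting material
20 | (2R)-1-(1H-imidazol-1-yl)-2-methylbutan-1-one | CC[C@@H](C)C(=O)n1ccnc1 | intermediate (not isolated)
21 | methyl (4R)-4-methyl-3-oxohexanoate | CC[C@@H](C)C(=O)CC(=O)OC | intermediate
22 | methyl 2-{2-[(2R)-butan-2-yl]-1,3-dioxolan-2-yl}acetate | CC[C@@H](C)C1(CC(=O)OC)OCCO1 | intermediate
23 | 2-{2-[(2R)-butan-2-yl]-1,3-dioxolan-2-yl}-N-methoxy-N-methylacetamide | CC[C@@H](C)C1(CC(=O)N(C)OC)OCCO1 | intermediate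
24 | methyl acetoacetate | COC(=O)CC(C)=O | starting material
25 | methyl 2-{[2,6-bis(benzyloxy)-4-methoxy-3-methyl-5-(2-methylpropanoyl)phenyl]methyl}-3-oxobutanoate (racemic) | COC(=O)C(Cc1c(OCc2ccccc2)c(C)c(OC)c(C(=O)C(C)C)c1OCc1ccccc1)C(C)=O | intermediate
26 | methyl 2-{[2,6-bis(benzyloxy)-4-methoxy-3-methyl-5-(2-methylpropanoyl)phenyl]methyl}-6-{2-[(2R)-butan-2-yl]-1,3-dioxolan-2-yl}-3,5-dioxohexanoate (C2 epimers) | CC[C@@H](C)C1(CC(=O)CC(=O)C(Cc2c(OCc3ccccc3)c(C)c(OC)c(C(=O)C(C)C)c2OCc2ccccc2)C(=O)OC)OCCO1 | intermediate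
27 | methyl 4-{[3-acetyl-2,6-bis(benzyloxy)-4-methoxy-5-methylphenyl]methyl}-2-{[2,6-bis(benzyloxy)-4-methoxy-3-methyl-5-(2-methylpropanoyl)phenyl]methyl}-6-{2-[(2R)-butan-2-yl]-1,3-dioxolan-2-yl}-3,5-dioxohexanoate (C2/C4 epimers) | CC[C@@H](C)C1(CC(=O)C(Cc2c(OCc3ccccc3)c(C)c(OC)c(C(C)=O)c2OCc2ccccc2)C(=O)C(Cc2c(OCc3ccccc3)c(C)c(OC)c(C(=O)C(C)C)c2OCc2ccccc2)C(=O)OC)OCCO1 | intermediate
28 | methyl (8R)-4-{[3-acetyl-2,6-bis(benzyloxy)-4-methoxy-5-methylphenyl]methyl}-2-{[2,6-bis(benzyloxy)-4-methoxy-3-methyl-5-(2-methylpropanoyl)phenyl]methyl}-8-methyl-3,5,7-trioxodecanoate (C2/C4 epimers) | CC[C@@H](C)C(=O)CC(=O)C(Cc1c(OCc2ccccc2)c(C)c(OC)c(C(C)=O)c1OCc1ccccc1)C(=O)C(Cc1c(OCc2ccccc2)c(C)c(OC)c(C(=O)C(C)C)c1OCc1ccccc1)C(=O)OC | intermediate (key-step precursor)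
29 | 2-[(2R)-2-methylbutanoyl]-4-(arm B)-6-(arm C)cyclohexane-1,3,5-trione | CC[C@@H](C)C(=O)C1C(=O)C(Cc2c(OCc3ccccc3)c(C)c(OC)c(C(C)=O)c2OCc2ccccc2)C(=O)C(Cc2c(OCc3ccccc3)c(C)c(OC)c(C(=O)C(C)C)c2OCc2ccccc2)C1=O | intermediate (not isolated)
30 | (2R)-1-[3-{[3-acetyl-2,6-bis(benzyloxy)-4-methoxy-5-methylphenyl]methyl}-5-{[2,6-bis(benzyloxy)-4-methoxy-3-methyl-5-(2-methylpropanoyl)phenyl]methyl}-2,4,6-trihydroxyphenyl]-2-methylbutan-1-one | CC[C@@H](C)C(=O)c1c(O)c(Cc2c(OCc3ccccc3)c(C)c(OC)c(C(C)=O)c2OCc2ccccc2)c(O)c(Cc2c(OCc3ccccc3)c(C)c(OC)c(C(=O)C(C)C)c2OCc2ccccc2)c1O | intermediate (key-step product)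
31 | CNP0169975.1, (2R)-1-[3-[(3-acetyl-2,6-dihydroxy-4-methoxy-5-methylphenyl)methyl]-5-{[2,6-dihydroxy-4-methoxy-3-methyl-5-(2-methylpropanoyl)phenyl]methyl}-2,4,6-trihydroxyphenyl]-2-methylbutan-1-one | CC[C@@H](C)C(=O)c1c(O)c(Cc2c(O)c(C)c(OC)c(C(C)=O)c2O)c(O)c(Cc2c(O)c(C)c(OC)c(C(=O)C(C)C)c2O)c1O | target

**Step count**

Total step count: 21.
Longest linear sequence: 12 (steps 1–6, then 16–21).

**Steps most likely to fail**

Step 20. Methoxide may cleave the chain by retro-Claisen attack on the substituted, poorly enolised C3 and C5 ketones faster than the crowded C6 enolate reaches the ester. The material may also come to rest as the lactone. The fallback takes ring A ready-made instead of folding it. It sets out from 18, 16 and 8.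
- Acid 18 is converted with oxalyl chloride and catalytic DMF into (2R)-2-methylbutanoyl chloride F1.
- F1 acylates commercial phloroglucinol (benzene-1,3,5-triol) under AlCl3 to give (2R)-2-methyl-1-(2,4,6-trihydroxyphenyl)butan-1-one F2.
- Acid-catalysed Friedel–Crafts benzylation of an excess of F2 with alcohol 16 (catalytic TsOH, dioxane) gives the mono-armed (2R)-1-[3-(arm B)-2,4,6-trihydroxyphenyl]-2-methylbutan-1-one F3.
- A second benzylation at the last free ring position with alcohol 8 gives 30, where the route is rejoined.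

Step 17. The terminal carbanion may be quenched by proton transfer from the alpha-CH2 of the Weinreb amide, which would be followed by beta-elimination and opening of the dioxolane, or by proton transfer from the isobutyryl group. Addition to the neopentyl-like amide carbonyl may also be slow. The fallback moves the strong-base step ahead of both arms. It sets out from 24 and 23.
- The dianion of 24 (NaH, then n-BuLi, THF) is acylated with 23 to give methyl 6-{2-[(2R)-butan-2-yl]-1,3-dioxolan-2-yl}-3,5-dioxohexanoate F4.
- Bromide 17 with K2CO3 alkylates the most acidic position, C4, to give methyl 4-(arm B)-6-{2-[(2R)-butan-2-yl]-1,3-dioxolan-2-yl}-3,5-dioxohexanoate F5.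
- Bromide 9 with K2CO3 then alkylates C2, the only doubly activated methylene left, while C4 could react only by forming a quaternary carbon. This gives 27, where the route is rejoined, and steps 16–18 are replaced.

Step 18. The very electron-rich bromide may ionise and decompose or alkylate the enolate on oxygen, and the diketo ester may lactonise under carbonate before it is alkylated. The fallback avoids the halide altogether. It sets out from 26 and aldehyde 15.
- Knoevenagel condensation (piperidinium acetate, toluene, molecular sieves) can take place only at C4, because the tertiary C2 cannot dehydrate. It gives the 4-arylmethylidene diketo ester F6.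
- Conjugate transfer hydrogenation with the Hantzsch ester (diethyl 2,6-dimethyl-1,4-dihydropyridine-3,5-dicarboxylate) leaves benzyl ethers and ketones alone. It gives 27, where the route is rejoined.

**Further compounds**

F1 | step 20 | (2R)-2-methylbutanoyl chloride | CC[C@@H](C)C(=O)Cl
F2 | step 20 | (2R)-2-methyl-1-(2,4,6-trihydroxyphenyl)butan-1-one | CC[C@@H](C)C(=O)c1c(O)cc(O)cc1O
F3 | step 20 | (2R)-1-[3-{[3-acetyl-2,6-bis(benzyloxy)-4-methoxy-5-methylphenyl]methyl}-2,4,6-trihydroxyphenyl]-2-methylbutan-1-one | CC[C@@H](C)C(=O)c1c(O)cc(O)c(Cc2c(OCc3ccccc3)c(C)c(OC)c(C(C)=O)c2OCc2ccccc2)c1O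
F4 | step 17 | methyl 6-{2-[(2R)-butan-2-yl]-1,3-dioxolan-2-yl}-3,5-dioxohexanoate | CC[C@@H](C)C1(CC(=O)CC(=O)CC(=O)OC)OCCO1
F5 | step 17 | methyl 4-{[3-acetyl-2,6-bis(benzyloxy)-4-methoxy-5-methylphenyl]methyl}-6-{2-[(2R)-butan-2-yl]-1,3-dioxolan-2-yl}-3,5-dioxohexanoate | CC[C@@H](C)C1(CC(=O)C(Cc2c(OCc3ccccc3)c(C)c(OC)c(C(C)=O)c2OCc2ccccc2)C(=O)CC(=O)OC)OCCO1
F6 | step 18 | methyl 4-{[3-acetyl-2,6-bis(benzyloxy)-4-methoxy-5-methylphenyl]methylidene}-2-{[2,6-bis(benzyloxy)-4-methoxy-3-methyl-5-(2-methylpropanoyl)phenyl]methyl}-6-{2-[(2R)-butan-2-yl]-1,3-dioxolan-2-yl}-3,5-dioxohexanoate (alkene geometry not defined) | CC[C@@H](C)C1(CC(=O)C(=Cc2c(OCc3ccccc3)c(C)c(OC)c(C(C)=O)c2OCc2ccccc2)C(=O)C(Cc2c(OCc3ccccc3)c(C)c(OC)c(C(=O)C(C)C)c2OCc2ccccc2)C(=O)OC)OCCO1
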